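Ring B is disconnected at C8–C9 (labdane numbering). The exocyclic C8=C17 methylene beside the side-chain-bearing methine C9 is read as the product of an Alder-ene reaction between a C8≡C17 alkyne and a C9=C11 olefin. A palladium-catalysed cycloisomerization of a 1,7-enyne therefore closes ring B, creates the C8=C17 methylene, sets C9 and leaves a C11=C12 vinyl group for a B-alkyl Suzuki union with a (Z)-iodobutenoate. The precursor is a monocyclic ring A cyclohexane with a (Z)-propenyl group on C10 and an (S)-homopropargylic silyl ether on C5; its contiguous centres C4, C5 and C10 are set earlier within a temporary bridged lactone (C18–O–C9).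

Key step: step 13

Remark: labdane numbering (C1–C20) is used for all intermediates. The absolute sense of the two reagent-controlled steps (2 and 8) is assigned from the accepted models for these reagent classes and is not verified; if either gave the opposite sense, the antipodal auxiliary or catalyst would be used with no other change.

Step 1
Reactants: 1 methyl 2-oxocyclohexane-1-carboxylate; 2 tert-butyl D-valinate
Product: 3 methyl 2-{[(2R)-1-tert-butoxy-3-methyl-1-oxobutan-2-yl]amino}cyclohex-1-ene-1-carboxylate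
Conditions: BF3·OEt2 (cat.), benzene, reflux, Dean–Stark trap
Reagents that add atoms: none
Why: Acid-catalysed condensation of the β-keto ester with the primary amine gives the hydrogen-bonded enamino ester (vinylogous carbamate formation) that carries the valine auxiliary.

Step 2
Reactants: 3 methyl 2-{[(2R)-1-tert-butoxy-3-methyl-1-oxobutan-2-yl]amino}cyclohex-1-ene-1-carboxylate
Product: 5 methyl (1S)-1-methyl-2-oxocyclohexane-1-carboxylate, via alkylated imine 4 (not isolated)
Conditions: LiN(i-Pr)2, toluene, −78 °C; HMPA (1 equiv); MeI; then 1 M aq. HCl, 0 °C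
Reagents that add atoms: iodomethane (CI)
Why: Asymmetric alkylation of the chelated lithio-enamine (chiral auxiliary enamine alkylation) should put the methyl group on the Re face of the ester-bearing ring carbon, setting the quaternary centre C10 as S, and mild acid hydrolysis of the imine returns the keto ester and the auxiliary.

Step 3
Reactants: 5 methyl (1S)-1-methyl-2-oxocyclohexane-1-carboxylate
Product: 6 methyl (1S)-1,3-dimethyl-2-oxocyclohexane-1-carboxylate (both C3 epimers)
Conditions: LiN(i-Pr)2, THF, −78 °C; MeI, −78 → 0 °C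
Reagents that add atoms: iodomethane (CI)
Why: Kinetic enolate alkylation at the only enolisable α-carbon (C4) installs the C19 methyl group; its configuration is immaterial because C4 is planarised again in step 4.

Step 4
Reactants: 6 methyl (1S)-1,3-dimethyl-2-oxocyclohexane-1-carboxylate
Product: 8 (1S,5S)-1,5-dimethyl-3-oxabicyclo[3.3.1]nonane-2,9-dione, via hydroxy ester 7 (not isolated)
Conditions: LiN(i-Pr)2, THF, −78 °C; CH2O (g, from cracked paraformaldehyde), −78 → 0 °C; aq. NH4Cl; then TsOH·H2O (cat.), toluene, 80 °C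
Reagents that add atoms: formaldehyde (C=O)
Why: Lithium enolate aldol addition to formaldehyde then acid-catalysed lactonisation: the ester carbonyl chelates lithium and lies pseudo-equatorial, so formaldehyde should enter anti to the pseudo-axial C10 methyl group (cis to the ester), and only this cis aldol can close the bridged δ-lactone, which locks C4 and C10 in the required cis-dimethyl relationship (an epimeric aldol stays open and can be returned to 6 by retro-aldol).

Step 5
Reactants: 8 (1S,5S)-1,5-dimethyl-3-oxabicyclo[3.3.1]nonane-2,9-dione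
Product: 9 (1S,5R)-1,5-dimethyl-9-methylidene-3-oxabicyclo[3.3.1]nonan-2-one
Conditions: Zn, CH2Br2, TiCl4, THF–CH2Cl2, 0 °C → rt
Reagents that add atoms: dibromomethane (BrCBr)
Why: Takai–Lombardo methylenation uses a non-basic titanium–zinc methylene reagent that should attack the hindered, non-enolisable bridging ketone and leave the lactone untouched.

Step 6
Reactants: 9 (1S,5R)-1,5-dimethyl-9-methylidene-3-oxabicyclo[3.3.1]nonan-2-one
Product: 11 (1S,5R,9S)-9-(hydroxymethyl)-1,5-dimethyl-3-oxabicyclo[3.3.1]nonan-2-one, via alkyl-9-BBN adduct 10 (not isolated)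
Conditions: 9-BBN, THF, 0 → 50 °C; then H2O2, aq. NaOAc, 0 °C → rt
Reagents that add atoms: hydrogen peroxide (OO)
Why: Hydroboration–oxidation places boron on the terminal carbon and should deliver hydrogen to C5 from the less hindered face over the lactone bridge (one axial hydrogen and a flat carbonyl against two axial hydrogens on the carbocyclic side), so the CH2OH group ends over the carbocycle, trans to C18 and C9 as the target requires.

Step 7
Reactants: 11 (1S,5R,9S)-9-(hydroxymethyl)-1,5-dimethyl-3-oxabicyclo[3.3.1]nonan-2-one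
Product: 12 (1S,5R,9S)-1,5-dimethyl-2-oxo-3-oxabicyclo[3.3.1]nonane-9-carbaldehyde
Conditions: Dess–Martin periodinane, NaHCO3, CH2Cl2, 0 °C → rt; used at once
Reagents that add atoms: none
Why: Dess–Martin oxidation under bicarbonate buffer should give the aldehyde (C6) without epimerising the adjacent centre C5.

Step 8
Reactants: 12 (1S,5R,9S)-1,5-dimethyl-2-oxo-3-oxabicyclo[3.3.1]nonane-9-carbaldehyde
Product: 13 (1S,5R,9S)-9-[(1S)-1-hydroxybut-3-yn-1-yl]-1,5-dimethyl-3-oxabicyclo[3.3.1]nonan-2-one
Conditions: allenylboronic acid pinacol ester, (S)-TRIP phosphoric acid (10 mol%), 4 Å molecular sieves, toluene, −20 °C → rt; aqueous work-up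
Reagents that add atoms: allenylboronic acid pinacol ester (C=C=CB1OC(C)(C)C(C)(C)O1)
Why: Chiral Brønsted acid-catalysed propargylation with an allenyl boronate (closed six-membered SE2' transition state) is catalyst-controlled because the two flanks of the aldehyde are nearly mirror images, and the (S)-catalyst should direct addition to the Si face to give the 6S carbinol.

Step 9
Reactants: 13 (1S,5R,9S)-9-[(1S)-1-hydroxybut-3-yn-1-yl]-1,5-dimethyl-3-oxabicyclo[3.3.1]nonan-2-one
Product: 14 (1S,5R,9S)-1,5-dimethyl-9-[(1S)-1-(triethylsilyloxy)but-3-yn-1-yl]-3-oxabicyclo[3.3.1]nonan-2-one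
Conditions: Et3SiOTf, 2,6-lutidine, CH2Cl2, −78 → 0 °C
Reagents that add atoms: triethylsilyl trifluoromethanesulfonate (CC[Si](CC)(CC)OS(=O)(=O)C(F)(F)F)
Why: Silylation of the hindered secondary alcohol with the silyl triflate masks O6 for the hydride, ylide and palladium steps.

Step 10
Reactants: 14 (1S,5R,9S)-1,5-dimethyl-9-[(1S)-1-(triethylsilyloxy)but-3-yn-1-yl]-3-oxabicyclo[3.3.1]nonan-2-one
Product: 15 (1S,5R,9S)-1,5-dimethyl-9-[(1S)-1-(triethylsilyloxy)but-3-yn-1-yl]-3-oxabicyclo[3.3.1]nonan-2-ol (lactol, both anomers)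
Conditions: i-Bu2AlH, CH2Cl2, −78 °C; aq. sodium potassium tartrate work-up
Reagents that add atoms: none
Why: Half-reduction of the lactone with i-Bu2AlH at low temperature should stop at the tetrahedral aluminate and give the lactol (C9 at the aldehyde level).

Step 11
Reactants: 15 (1S,5R,9S)-1,5-dimethyl-9-[(1S)-1-(triethylsilyloxy)but-3-yn-1-yl]-3-oxabicyclo[3.3.1]nonan-2-ol
Product: 16 [(1R,2R,3R)-1,3-dimethyl-3-[(1Z)-prop-1-en-1-yl]-2-[(1S)-1-(triethylsilyloxy)but-3-yn-1-yl]cyclohexyl]methanol
Conditions: EtPPh3Br, KN(SiMe3)2, THF, 0 °C; then 15, −78 °C → rt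
Reagents that add atoms: ethyltriphenylphosphonium bromide (CC[P+](c1ccccc1)(c1ccccc1)c1ccccc1.[Br-])
Why: Wittig olefination of the lactol through its open hydroxy-aldehyde form with the non-stabilised ylide should give the (Z)-propenyl group on C10 and at the same time open the temporary ring and free the C18 hydroxyl.

Step 12
Reactants: 16 [(1R,2R,3R)-1,3-dimethyl-3-[(1Z)-prop-1-en-1-yl]-2-[(1S)-1-(triethylsilyloxy)but-3-yn-1-yl]cyclohexyl]methanol
Product: 17 [(1R,2R,3R)-1,3-dimethyl-3-[(1Z)-prop-1-en-1-yl]-2-[(1S)-1-(triethylsilyloxy)but-3-yn-1-yl]cyclohexyl]methyl benzoate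
Conditions: BzCl, pyridine, DMAP (cat.), CH2Cl2, 0 °C → rt
Reagents that add atoms: benzoyl chloride (O=C(Cl)c1ccccc1)
Why: Acylation (nucleophilic catalysis by DMAP) of the only free hydroxyl installs the C18 benzoate of the target.

Step 13
Reactants: 17 [(1R,2R,3R)-1,3-dimethyl-3-[(1Z)-prop-1-en-1-yl]-2-[(1S)-1-(triethylsilyloxy)but-3-yn-1-yl]cyclohexyl]methyl benzoate
Product: 18 (4R,5R,6S,9S,10R)-6-(triethylsilyloxy)-13,14,15,16-tetranorlabda-8(17),11-dien-18-yl benzoate
Conditions: Pd(OAc)2 (5 mol%), N,N'-bis(benzylidene)ethylenediamine (10 mol%), benzene, 60 °C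
Reagents that add atoms: none
Why: Palladium-catalysed Alder-ene cycloisomerization of the 1,7-enyne: the divalent palladium catalyst engages the C8≡C17 alkyne and the C9=C11 olefin and forms the C8–C9 bond with palladium on C11 (palladacyclopentene or vinyl-palladium carbopalladation manifold), then β-hydride elimination from the C12 methyl and C17–H reductive elimination release the 1,4-diene and the catalyst. The closest known reaction type is the cycloisomerization of 1,6- and 1,7-enynes to exo-methylene carbocycles that bear a vinyl group. Ring B closes in the 6-exo mode with respect to both π systems (C17 and C11 stay outside the ring). The new centre C9 should be set by a chair-like transition state held by ring A: the C5 and C10 substituents are vicinal and equatorial, the C6 silyloxy group is equatorial and C11 takes the equatorial position, so H-9 is axial (α) and anti to the axial C10 methyl. The step needs β-hydride elimination toward C12 and not toward H-9 (which would give the conjugated 1,3-diene); this should be secured because the ring C9–H bond cannot become syn-coplanar with the C11–Pd bond in the metallacycle, whereas the freely rotating C12 methyl can. The benzoate and the silyl ether are spectators.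

Step 14
Reactants: 19 but-2-ynoic acid
Product: 20 (2Z)-3-iodobut-2-enoic acid
Conditions: NaI, AcOH, 115 °C
Reagents that add atoms: sodium iodide ([Na+].[I-])
Why: Anti addition of HI across the ynoic acid (conjugate hydroiodination) should give the Z iodoalkenoic acid with iodine cis to the carboxyl group.

Step 15
Reactants: 20 (2Z)-3-iodobut-2-enoic acid
Product: 21 2-(trimethylsilyl)ethyl (2Z)-3-iodobut-2-enoate
Conditions: Me3SiCH2CH2OH, DCC, DMAP (cat.), CH2Cl2, 0 °C → rt
Reagents that add atoms: 2-(trimethylsilyl)ethanol (C[Si](C)(C)CCO)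
Why: Steglich esterification gives the fluoride-labile 2-(trimethylsilyl)ethyl ester without touching the vinyl iodide geometry.

Step 16
Reactants: 18 (4R,5R,6S,9S,10R)-6-(triethylsilyloxy)-13,14,15,16-tetranorlabda-8(17),11-dien-18-yl benzoate; 21 2-(trimethylsilyl)ethyl (2Z)-3-iodobut-2-enoate
Product: 23 2-(trimethylsilyl)ethyl (13Z)-18-(benzoyloxy)-6α-(triethylsilyloxy)labda-8(17),13-dien-15-oate, via alkyl(disiamyl)borane 22 (not isolated)
Conditions: (Sia)2BH (from BH3·THF and 2-methylbut-2-ene), THF, 0 °C; then 21, Pd(dppf)Cl2 (5 mol%), AsPh3, aq. Cs2CO3, DMF, rt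
Reagents that add atoms: none
Why: The bulky dialkylborane should hydroborate the monosubstituted C11=C12 vinyl group in preference to the 1,1-disubstituted C8=C17 methylene, and the B-alkyl Suzuki–Miyaura coupling of the primary alkylborane with the vinyl iodide proceeds with retention to give the 13Z enoate.

Step 17
Reactants: 23 2-(trimethylsilyl)ethyl (13Z)-18-(benzoyloxy)-6α-(triethylsilyloxy)labda-8(17),13-dien-15-oate
Product: 24 (13Z)-18-(benzoyloxy)-6α-hydroxylabda-8(17),13-dien-15-oic acid (CNP0304840.1)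
Conditions: Bu4NF, THF, 0 °C → rt; aq. NH4Cl
Reagents that add atoms: none
Why: Fluoride should cleave the triethylsilyl ether and fragment the 2-(trimethylsilyl)ethyl ester (β-elimination of ethene) in one operation, while the primary benzoate, the thermodynamically preferred acyl position, stays in place.

Compound list
1 | methyl 2-oxocyclohexane-1-carboxylate | COC(=O)C1CCCCC1=O | starting material
2 | tert-butyl D-valinate | CC(C)[C@@H](N)C(=O)OC(C)(C)C | starting material
3 | methyl 2-{[(2R)-1-tert-butoxy-3-methyl-1-oxobutan-2-yl]amino}cyclohex-1-ene-1-carboxylate | COC(=O)C1=C(N[C@H](C(C)C)C(=O)OC(C)(C)C)CCCC1 | intermediate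
4 | methyl (1S)-2-{[(2R)-1-tert-butoxy-3-methyl-1-oxobutan-2-yl]imino}-1-methylcyclohexane-1-carboxylate (alkylated imine) | COC(=O)[C@@]1(C)CCCCC1=N[C@H](C(C)C)C(=O)OC(C)(C)C | intermediate (not isolated)
5 | methyl (1S)-1-methyl-2-oxocyclohexane-1-carboxylate | COC(=O)[C@@]1(C)CCCCC1=O | intermediate
6 | methyl (1S)-1,3-dimethyl-2-oxocyclohexane-1-carboxylate (both C3 epimers) | COC(=O)[C@@]1(C)CCCC(C)C1=O | intermediate
7 | methyl (1S,3S)-3-(hydroxymethyl)-1,3-dimethyl-2-oxocyclohexane-1-carboxylate (hydroxy ester) | COC(=O)[C@@]1(C)CCC[C@@](C)(CO)C1=O | intermediate (not isolated)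
8 | (1S,5S)-1,5-dimethyl-3-oxabicyclo[3.3.1]nonane-2,9-dione | O=C1[C@]2(C)COC(=O)[C@@]1(C)CCC2 | intermediate
9 | (1S,5R)-1,5-dimethyl-9-methylidene-3-oxabicyclo[3.3.1]nonan-2-one | C=C1[C@]2(C)COC(=O)[C@@]1(C)CCC2 | intermediate
10 | B-alkyl-9-borabicyclo[3.3.1]nonane adduct of 9 (boron on the new CH2, hydrogen on C5 syn to the lactone bridge) | C(B1C2CCCC1CCC2)[C@H]1[C@]2(C)COC(=O)[C@@]1(C)CCC2 | intermediate (not isolated)
11 | (1S,5R,9S)-9-(hydroxymethyl)-1,5-dimethyl-3-oxabicyclo[3.3.1]nonan-2-one | OC[C@H]1[C@]2(C)COC(=O)[C@@]1(C)CCC2 | intermediate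
12 | (1S,5R,9S)-1,5-dimethyl-2-oxo-3-oxabicyclo[3.3.1]nonane-9-carbaldehyde | O=C[C@H]1[C@]2(C)COC(=O)[C@@]1(C)CCC2 | intermediate
13 | (1S,5R,9S)-9-[(1S)-1-hydroxybut-3-yn-1-yl]-1,5-dimethyl-3-oxabicyclo[3.3.1]nonan-2-one | C#CC[C@H](O)[C@H]1[C@]2(C)COC(=O)[C@@]1(C)CCC2 | intermediate
14 | (1S,5R,9S)-1,5-dimethyl-9-[(1S)-1-(triethylsilyloxy)but-3-yn-1-yl]-3-oxabicyclo[3.3.1]nonan-2-one | C#CC[C@H](O[Si](CC)(CC)CC)[C@H]1[C@]2(C)COC(=O)[C@@]1(C)CCC2 | intermediate
15 | (1S,5R,9S)-1,5-dimethyl-9-[(1S)-1-(triethylsilyloxy)but-3-yn-1-yl]-3-oxabicyclo[3.3.1]nonan-2-ol (lactol, both anomers) | C#CC[C@H](O[Si](CC)(CC)CC)[C@H]1[C@]2(C)COC(O)[C@@]1(C)CCC2 | intermediate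
16 | [(1R,2R,3R)-1,3-dimethyl-3-[(1Z)-prop-1-en-1-yl]-2-[(1S)-1-(triethylsilyloxy)but-3-yn-1-yl]cyclohexyl]methanol | C#CC[C@H](O[Si](CC)(CC)CC)[C@H]1[C@](C)(CO)CCC[C@]1(C)/C=C\C | intermediate
17 | [(1R,2R,3R)-1,3-dimethyl-3-[(1Z)-prop-1-en-1-yl]-2-[(1S)-1-(triethylsilyloxy)but-3-yn-1-yl]cyclohexyl]methyl benzoate | C#CC[C@H](O[Si](CC)(CC)CC)[C@H]1[C@](C)(COC(=O)c2ccccc2)CCC[C@]1(C)/C=C\C | intermediate
18 | (4R,5R,6S,9S,10R)-6-(triethylsilyloxy)-13,14,15,16-tetranorlabda-8(17),11-dien-18-yl benzoate | C=C1C[C@H](O[Si](CC)(CC)CC)[C@H]2[C@](C)(COC(=O)c3ccccc3)CCC[C@]2(C)[C@H]1C=C | intermediate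
19 | but-2-ynoic acid | CC#CC(=O)O | starting material
20 | (2Z)-3-iodobut-2-enoic acid | C/C(I)=C/C(=O)O | intermediate
21 | 2-(trimethylsilyl)ethyl (2Z)-3-iodobut-2-enoate | C/C(I)=C/C(=O)OCC[Si](C)(C)C | intermediate
22 | C12 bis(3-methylbutan-2-yl)borane from 18 (alkyl(disiamyl)borane) | C=C1C[C@H](O[Si](CC)(CC)CC)[C@H]2[C@](C)(COC(=O)c3ccccc3)CCC[C@]2(C)[C@H]1CCB(C(C)C(C)C)C(C)C(C)C | intermediate (not isolated)
23 | 2-(trimethylsilyl)ethyl (13Z)-18-(benzoyloxy)-6α-(triethylsilyloxy)labda-8(17),13-dien-15-oate | C=C1C[C@H](O[Si](CC)(CC)CC)[C@H]2[C@](C)(COC(=O)c3ccccc3)CCC[C@]2(C)[C@H]1CC/C(C)=C\C(=O)OCC[Si](C)(C)C | intermediate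
24 | (13Z)-18-(benzoyloxy)-6α-hydroxylabda-8(17),13-dien-15-oic acid (4R,5R,6S,9S,10R) | C=C1C[C@H](O)[C@H]2[C@](C)(COC(=O)c3ccccc3)CCC[C@]2(C)[C@H]1CC/C(C)=C\C(=O)O | target

Total step count: 17. Longest linear sequence: 15 (steps 1–13, 16 and 17).

Steps most likely to fail

Step 13 (key step). The carbometalation has to take place at the olefin carbon C9 next to the quaternary C10 and may be slow, so alkyne oligomerisation can compete; β-hydride elimination toward the ring would give the conjugated 1,3-diene. The fallback sets out from lactol 15 and forms the same C8–C9 bond by electrophilic alkyne activation. Wittig reaction of 15 with the ylide from [2-(trimethylsilyl)ethyl]triphenylphosphonium iodide and KN(SiMe3)2 should give the allylsilane [(1R,2R,3R)-1,3-dimethyl-2-[(1S)-1-(triethylsilyloxy)but-3-yn-1-yl]-3-[(1Z)-3-(trimethylsilyl)prop-1-en-1-yl]cyclohexyl]methanol F1. Benzoylation (BzCl, pyridine, DMAP) gives its benzoate [(1R,2R,3R)-1,3-dimethyl-2-[(1S)-1-(triethylsilyloxy)but-3-yn-1-yl]-3-[(1Z)-3-(trimethylsilyl)prop-1-en-1-yl]cyclohexyl]methyl benzoate F2. PtCl2 (5 mol%) in methanol at 65 °C then activates the alkyne for SE2' attack by C9 of the allylsilane, and protodemetalation with loss of the silyl group delivers 18, where the route is rejoined.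

Step 16. Discrimination between the vinyl group and the exocyclic methylene in the hydroboration may be incomplete, and transfer of the primary alkyl group from the dialkylborane to palladium may be sluggish. The fallback sets out from 18 and separates the two events. Hydroboration with pinacolborane catalysed by [Ir(cod)Cl]2 and bis(diphenylphosphino)methane, which is selective for monosubstituted terminal olefins, should give 2-[(4R,5R,6S,9S,10R)-18-(benzoyloxy)-6-(triethylsilyloxy)-13,14,15,16-tetranorlabd-8(17)-en-12-yl]-4,4,5,5-tetramethyl-1,3,2-dioxaborolane F3. Treatment with KHF2 in aqueous methanol gives the potassium [(4R,5R,6S,9S,10R)-18-(benzoyloxy)-6-(triethylsilyloxy)-13,14,15,16-tetranorlabd-8(17)-en-12-yl]trifluoroborate F4. Cross-coupling of F4 with 21 (Pd(dppf)Cl2, Cs2CO3, toluene–water, 80 °C) rejoins the route at 23.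

Step 8. Addition to the aldehyde flanked by two quaternary carbons may be slow, facial control at C6 by the catalyst may be insufficient, and C5 may epimerise during a long reaction. The fallback sets out from aldehyde 12 and moves the stereocontrol to a ketone reduction. Barbier propargylation (Zn, propargyl bromide, THF–aq. NH4Cl) gives (1S,5R,9S)-9-(1-hydroxybut-3-yn-1-yl)-1,5-dimethyl-3-oxabicyclo[3.3.1]nonan-2-one (both carbinol epimers) F5. Buffered Dess–Martin oxidation gives the ynone (1S,5R,9S)-9-(but-3-ynoyl)-1,5-dimethyl-3-oxabicyclo[3.3.1]nonan-2-one F6. Corey–Bakshi–Shibata reduction with the (R)-2-methyl-oxazaborolidine and BH3·SMe2 at −40 °C should differentiate the large bicyclic residue from the small propargyl group and return the 6S carbinol 13.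

Further compounds
F1 | step 13 | [(1R,2R,3R)-1,3-dimethyl-2-[(1S)-1-(triethylsilyloxy)but-3-yn-1-yl]-3-[(1Z)-3-(trimethylsilyl)prop-1-en-1-yl]cyclohexyl]methanol | C#CC[C@H](O[Si](CC)(CC)CC)[C@H]1[C@](C)(CO)CCC[C@]1(C)/C=C\C[Si](C)(C)C
F2 | step 13 | [(1R,2R,3R)-1,3-dimethyl-2-[(1S)-1-(triethylsilyloxy)but-3-yn-1-yl]-3-[(1Z)-3-(trimethylsilyl)prop-1-en-1-yl]cyclohexyl]methyl benzoate | C#CC[C@H](O[Si](CC)(CC)CC)[C@H]1[C@](C)(COC(=O)c2ccccc2)CCC[C@]1(C)/C=C\C[Si](C)(C)C
F3 | step 16 | 2-[(4R,5R,6S,9S,10R)-18-(benzoyloxy)-6-(triethylsilyloxy)-13,14,15,16-tetranorlabd-8(17)-en-12-yl]-4,4,5,5-tetramethyl-1,3,2-dioxaborolane | C=C1C[C@H](O[Si](CC)(CC)CC)[C@H]2[C@](C)(COC(=O)c3ccccc3)CCC[C@]2(C)[C@H]1CCB1OC(C)(C)C(C)(C)O1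
F4 | step 16 | potassium [(4R,5R,6S,9S,10R)-18-(benzoyloxy)-6-(triethylsilyloxy)-13,14,15,16-tetranorlabd-8(17)-en-12-yl]trifluoroborate | C=C1C[C@H](O[Si](CC)(CC)CC)[C@H]2[C@](C)(COC(=O)c3ccccc3)CCC[C@]2(C)[C@H]1CC[B-](F)(F)F.[K+]
F5 | step 8 | (1S,5R,9S)-9-(1-hydroxybut-3-yn-1-yl)-1,5-dimethyl-3-oxabicyclo[3.3.1]nonan-2-one (both carbinol epimers) | C#CCC(O)[C@H]1[C@]2(C)COC(=O)[C@@]1(C)CCC2
F6 | step 8 | (1S,5R,9S)-9-(but-3-ynoyl)-1,5-dimethyl-3-oxabicyclo[3.3.1]nonan-2-one | C#CCC(=O)[C@H]1[C@]2(C)COC(=O)[C@@]1(C)CCC2
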